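## Retrosynthetic overview

1. Target 26 ⇐ desilylation of 25 ⇐ Steglich esterification of the C8-OH of 20 with acid 24. The C11=C13 methylene is carried as a Me2N-CH2 adduct and released in 17 → 19.
2. Ten-membered carbocycle (second ring formed): ring-closing metathesis makes the (Z)-C1=C10 bond of open-chain lactone 16.
3. γ-Lactone (first ring formed, key step): in one flask the allylic 3-(dimethylamino)propanoate 13 becomes 16. An Ireland–Claisen rearrangement makes C11–C7, then Pd(0)-catalysed net syn-1,4 opening of the resulting vinyl epoxide by the carboxylate makes O–C6.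
4. Enabling feature: the lactone oxygen on C6 is allylic and stands 1,4 across the C4=C5 bond to the C15 hydroxyl (O–C6–C5=C4–C15–O), and C7 is the γ-terminus of the C5–C6–C7 allyl unit. A C5 ester of a C4/C15-epoxy allylic alcohol therefore encodes C11–C7, O–C6, the C4=C5 geometry and the C15 oxygen.
5. 13 ⇐ Sharpless epoxidation and acylation of bis-allylic alcohol 9 ⇐ Red-Al reduction of 8 ⇐ ProPhenol alkynylation of enal 7 (from hex-5-enal) with alkyne 5 (Keck methallylation of a silylpropynal).

Key step: step 8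

Numbering remark: germacrane numbering is used for all intermediates (C1–C10 ring carbons, C11–C13 lactone carbons, C14 methyl on C10, C15 on C4).

Assumption: (R,R)-ProPhenol is taken to deliver the alkynylzinc to the Re face of enal 7 in step 4; if the sense is the opposite, its antipode is used, and in either case the reagent-controlled epoxidation of step 6 converts only the (5R)-carbinol into 10.

## Route

Step 1
Reactants: 1 3-(trimethylsilyl)prop-2-ynal; 2 tributyl(2-methylprop-2-en-1-yl)stannane
Product: 3 (3S)-5-methyl-1-(trimethylsilyl)hex-5-en-1-yn-3-ol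
Conditions: (S)-BINOL (20 mol%), Ti(OiPr)4 (10 mol%), 4 Å MS, CH2Cl2, −20 °C; aq. NaHCO3
Reagents that add atoms: none
Why: Keck-type catalytic asymmetric allylstannane addition, in which the (S)-BINOL–Ti(IV) Lewis acid activates the ynal and directs the methallyl group to its Si face, should set C8 (S).

Step 2
Reactants: 3 (3S)-5-methyl-1-(trimethylsilyl)hex-5-en-1-yn-3-ol
Product: 5 1-methoxy-4-({[(3S)-5-methylhex-5-en-1-yn-3-yl]oxy}methyl)benzene, via silylalkyne PMB ether 4 (not isolated)
Conditions: NaH, PMBCl, n-Bu4NI (cat.), DMF, 0 °C → rt; then MeOH, K2CO3, rt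
Reagents that add atoms: 4-methoxybenzyl chloride (COc1ccc(CCl)cc1)
Why: Williamson etherification of the sodium alkoxide, followed in the same flask by methoxide-mediated protodesilylation of the alkynylsilane, should give the terminal alkyne without touching the stereocentre.

Step 3
Reactants: 6 hex-5-enal
Product: 7 2-methylidenehex-5-enal
Conditions: 37% aq. CH2O, pyrrolidine (10 mol%), propionic acid (10 mol%), i-PrOH, 45 °C
Reagents that add atoms: formaldehyde (C=O)
Why: Organocatalytic Mannich condensation–elimination (α-methylenation of an aldehyde) should give the 2-substituted acrolein and introduces C15.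

Step 4
Reactants: 5 1-methoxy-4-({[(3S)-5-methylhex-5-en-1-yn-3-yl]oxy}methyl)benzene; 7 2-methylidenehex-5-enal
Product: 8 (6S,9S)-9-[(4-methoxybenzyl)oxy]-11-methyl-5-methylidenedodeca-1,11-dien-7-yn-6-ol
Conditions: (R,R)-ProPhenol (20 mol%), Ph3P=O (40 mol%), Me2Zn, PhMe, 0 °C → rt; aq. NH4Cl
Reagents that add atoms: none
Why: Zn–ProPhenol-catalysed enantioselective alkynylation of an enal should deliver the alkynylzinc to the Re face of the aldehyde under catalyst control, which sets C5 (S as the propargylic alcohol).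

Step 5
Reactants: 8 (6S,9S)-9-[(4-methoxybenzyl)oxy]-11-methyl-5-methylidenedodeca-1,11-dien-7-yn-6-ol
Product: 9 (6R,7E,9S)-9-[(4-methoxybenzyl)oxy]-11-methyl-5-methylidenedodeca-1,7,11-trien-6-ol
Conditions: Red-Al, THF, 0 °C → rt; aq. Rochelle salt
Reagents that add atoms: none
Why: Hydroxyl-directed trans-hydroalumination of the propargylic alcohol by Red-Al and protonolysis should give the (E)-C6=C7 alkene only (the descriptor at C5 changes from S to R by priority, not by geometry).

Step 6
Reactants: 9 (6R,7E,9S)-9-[(4-methoxybenzyl)oxy]-11-methyl-5-methylidenedodeca-1,7,11-trien-6-ol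
Product: 10 (1R,2E,4S)-1-[(2S)-2-(but-3-en-1-yl)oxiran-2-yl]-4-[(4-methoxybenzyl)oxy]-6-methylhepta-2,6-dien-1-ol
Conditions: Ti(OiPr)4 (15 mol%), D-(−)-DIPT (18 mol%), t-BuOOH (decane), 4 Å MS, CH2Cl2, −20 °C
Reagents that add atoms: tert-butyl hydroperoxide (CC(C)(C)OO)
Why: Sharpless asymmetric epoxidation in the matched sense: with D-(−)-DIPT the (5R)-carbinol should be epoxidised at the 1,1-disubstituted C4=C15 alkene on the face that gives the erythro (4S,5R) epoxy alcohol, the C6=C7 alkene being the mismatched partner of the same catalyst and the non-allylic alkenes inert, which sets C4.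

Step 7
Reactants: 10 (1R,2E,4S)-1-[(2S)-2-(but-3-en-1-yl)oxiran-2-yl]-4-[(4-methoxybenzyl)oxy]-6-methylhepta-2,6-dien-1-ol; 11 acryloyl chloride
Product: 13 (1R,2E,4S)-1-[(2S)-2-(but-3-en-1-yl)oxiran-2-yl]-4-[(4-methoxybenzyl)oxy]-6-methylhepta-2,6-dien-1-yl 3-(dimethylamino)propanoate, via acrylate ester 12 (not isolated)
Conditions: acryloyl chloride, Et3N, CH2Cl2, 0 °C; then Me2NH (2 M in THF), 0 °C → rt
Reagents that add atoms: dimethylamine (CNC)
Why: O-acylation followed by aza-Michael addition of dimethylamine to the acrylate should give the β-amino ester, the amine adduct being the usual latent form of an α-methylene lactone.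

Step 8
Reactants: 13 (1R,2E,4S)-1-[(2S)-2-(but-3-en-1-yl)oxiran-2-yl]-4-[(4-methoxybenzyl)oxy]-6-methylhepta-2,6-dien-1-yl 3-(dimethylamino)propanoate
Product: 16 (4R,5R)-5-[(1Z)-2-{[(tert-butyldimethylsilyl)oxy]methyl}hexa-1,5-dien-1-yl]-3-[(dimethylamino)methyl]-4-{(1S)-1-[(4-methoxybenzyl)oxy]-3-methylbut-3-en-1-yl}oxolan-2-one (C11 epimers), via silyl ketene acetal 14 (not isolated), via rearranged silyl ester 15 (not isolated)
Conditions: LDA, TBSCl, THF/DMPU, −78 → 60 °C; then Pd(PPh3)4 (5 mol%), 40 °C, same flask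
Reagents that add atoms: tert-butyldimethylsilyl chloride (CC(C)(C)[Si](C)(C)Cl)
Why: Proposed new method: a one-flask relay in which LDA/TBSCl converts the ester into silyl ketene acetal 14, which undergoes Ireland–Claisen [3,3] rearrangement through a chair transition state (C4 pseudo-equatorial) to make C11–C7 and leave an (E)-vinyl epoxide; added Pd(0) then ionises the epoxide to a π-allyl-Pd alkoxide, the alkoxide takes the TBS group from the silyl ester, and the freed carboxylate attacks C6 to make O–C6 (closest known reaction types: Ireland–Claisen rearrangement of allylic esters and Pd(0)-catalysed 1,4-addition of carboxylic acids to vinyl epoxides). The lactone closes by 5-exo attack of the carboxylate on the C6 terminus of the C4–C5–C6 π-allyl unit, the seven-membered alternative at the fully substituted C4 terminus being disfavoured. C7 is set by 1,3-chirality transfer from the C5 carbinol centre (suprafacial shift across the (E)-C6=C7 bond), while the C11 centre forms as a mixture that is erased in step 10. C6 is set by double inversion at palladium (Pd anti to the epoxide C–O, carboxylate anti to Pd), so the lactone oxygen enters on the face the epoxide oxygen left; with the (4R)-epoxide this is the face that gives the 6,7-trans lactone through the conformer with H7 inside. The same π-allyl rotamer has C3 syn and C15 anti, which fixes the required C4=C5 geometry (CH2O cis to C6) and releases the C15 oxygen as its TBS ether. The step needs chemoselective enolisation (13 has a single enolisable ester, and TBSCl as internal quench keeps the enolate from attacking the epoxide or losing the amine) and capture of the π-allyl before Pd–Pd exchange scrambles its face, which the tethered carboxylate and the low Pd loading should secure.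

Step 9
Reactants: 16 open-chain lactone (as named in step 8)
Product: 17 (6R,7R,8S)-15-[(tert-butyldimethylsilyl)oxy]-13-(dimethylamino)-8-[(4-methoxybenzyl)oxy]-11,13-dihydrogermacra-1(10)Z,4Z-dien-12,6-olide (C11 epimers)
Conditions: CSA (1.0 equiv), then Hoveyda–Grubbs II (10 mol%), PhMe (1 mM), 80 °C; aq. NaHCO3
Reagents that add atoms: none
Why: Ring-closing metathesis between the monosubstituted C1 vinyl and the 1,1-disubstituted C10 isopropenyl groups (amine masked as its ammonium salt) should release ethene and give the less strained (Z)-cycloalkene expected for a ten-membered ring, the trisubstituted C4=C5 bond not taking part.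

Step 10
Reactants: 17 ten-membered amino lactone (as named in step 9)
Product: 19 (6R,7R,8S)-15-[(tert-butyldimethylsilyl)oxy]-8-[(4-methoxybenzyl)oxy]germacra-1(10)Z,4Z,11(13)-trien-12,6-olide, via trimethylammonium iodide 18 (not isolated)
Conditions: MeI, THF, rt; then sat. aq. NaHCO3, EtOAc, rt
Reagents that add atoms: none
Why: Quaternisation of the tertiary amine followed by base-induced E1cB (Hofmann-type) elimination of trimethylamine should regenerate the conjugated exocyclic methylene and remove the C11 stereocentre.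

Step 11
Reactants: 19 α-methylene lactone PMB ether (as named in step 10)
Product: 20 (6R,7R,8S)-15-[(tert-butyldimethylsilyl)oxy]-8-hydroxygermacra-1(10)Z,4Z,11(13)-trien-12,6-olide
Conditions: DDQ, CH2Cl2/pH 7 buffer, 0 °C
Reagents that add atoms: none
Why: Oxidative PMB cleavage by DDQ (benzylic hydride abstraction, hydrolysis of the oxocarbenium ion) should free the C8 hydroxyl without touching the silyl ether, the lactone or the isolated alkenes.

Step 12
Reactants: 21 1-[(tert-butyldimethylsilyl)oxy]propan-2-one; 22 triethyl phosphonoacetate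
Product: 23 ethyl (2E)-4-[(tert-butyldimethylsilyl)oxy]-3-methylbut-2-enoate
Conditions: NaH, THF, 0 °C → rt
Reagents that add atoms: none
Why: Horner–Wadsworth–Emmons olefination of the α-silyloxy ketone should place the ester trans to the larger CH2OTBS group, giving the (E)-enoate (any Z isomer removed by chromatography).

Step 13
Reactants: 23 ethyl (2E)-4-[(tert-butyldimethylsilyl)oxy]-3-methylbut-2-enoate
Product: 24 (2E)-4-[(tert-butyldimethylsilyl)oxy]-3-methylbut-2-enoic acid
Conditions: LiOH, THF/H2O, 0 °C → rt; then 1 M HCl to pH 4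
Reagents that add atoms: lithium hydroxide ([Li+].[OH-])
Why: Saponification of the ethyl ester and mild acidification should leave the primary TBS ether and the alkene geometry intact.

Step 14
Reactants: 20 C8 alcohol (as named in step 11); 24 (2E)-4-[(tert-butyldimethylsilyl)oxy]-3-methylbut-2-enoic acid
Product: 25 (6R,7R,8S)-15-[(tert-butyldimethylsilyl)oxy]-8-{[(2E)-4-[(tert-butyldimethylsilyl)oxy]-3-methylbut-2-enoyl]oxy}germacra-1(10)Z,4Z,11(13)-trien-12,6-olide
Conditions: DCC, DMAP (cat.), CH2Cl2, 0 °C → rt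
Reagents that add atoms: none
Why: Steglich esterification of the secondary C8 alcohol under neutral conditions should avoid deconjugation of the enoyl group and addition to the methylene lactone.

Step 15
Reactants: 25 bis-silyl ether (as named in step 14)
Product: 26 (6R,7R,8S)-15-hydroxy-8-{[(2E)-4-hydroxy-3-methylbut-2-enoyl]oxy}germacra-1(10)Z,4Z,11(13)-trien-12,6-olide (CNP0233978.1)
Conditions: HF·pyridine, pyridine, THF, 0 °C → rt
Reagents that add atoms: none
Why: Buffered HF·pyridine should cleave both primary TBS ethers while the two esters, the Michael acceptor and the 1,5-diene survive, giving the target.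

## Compound list

1 | 3-(trimethylsilyl)prop-2-ynal | C[Si](C)(C)C#CC=O | starting material
2 | tributyl(2-methylprop-2-en-1-yl)stannane | CCCC[Sn](CCCC)(CCCC)CC(C)=C | starting material
3 | (3S)-5-methyl-1-(trimethylsilyl)hex-5-en-1-yn-3-ol | C=C(C)C[C@H](O)C#C[Si](C)(C)C | intermediate
4 | {(3S)-3-[(4-methoxybenzyl)oxy]-5-methylhex-5-en-1-yn-1-yl}trimethylsilane | C=C(C)C[C@H](OCc1ccc(OC)cc1)C#C[Si](C)(C)C | intermediate (not isolated)
5 | 1-methoxy-4-({[(3S)-5-methylhex-5-en-1-yn-3-yl]oxy}methyl)benzene | C=C(C)C[C@H](OCc1ccc(OC)cc1)C#C | intermediate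
6 | hex-5-enal | C=CCCCC=O | starting material
7 | 2-methylidenehex-5-enal | C=CCCC(=C)C=O | intermediate
8 | (6S,9S)-9-[(4-methoxybenzyl)oxy]-11-methyl-5-methylidenedodeca-1,11-dien-7-yn-6-ol | C=CCCC(=C)[C@H](O)C#C[C@@H](OCc1ccc(OC)cc1)CC(C)=C | intermediate
9 | (6R,7E,9S)-9-[(4-methoxybenzyl)oxy]-11-methyl-5-methylidenedodeca-1,7,11-trien-6-ol | C=CCCC(=C)[C@H](O)/C=C/[C@@H](OCc1ccc(OC)cc1)CC(C)=C | intermediate
10 | (1R,2E,4S)-1-[(2S)-2-(but-3-en-1-yl)oxiran-2-yl]-4-[(4-methoxybenzyl)oxy]-6-methylhepta-2,6-dien-1-ol | C=CCC[C@]1(CO1)[C@H](O)/C=C/[C@@H](OCc1ccc(OC)cc1)CC(C)=C | intermediate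
11 | acryloyl chloride (prop-2-enoyl chloride) | C=CC(=O)Cl | starting material
12 | (1R,2E,4S)-1-[(2S)-2-(but-3-en-1-yl)oxiran-2-yl]-4-[(4-methoxybenzyl)oxy]-6-methylhepta-2,6-dien-1-yl prop-2-enoate | C=CCC[C@]1(CO1)[C@H](OC(=O)C=C)/C=C/[C@@H](OCc1ccc(OC)cc1)CC(C)=C | intermediate (not isolated)
13 | (1R,2E,4S)-1-[(2S)-2-(but-3-en-1-yl)oxiran-2-yl]-4-[(4-methoxybenzyl)oxy]-6-methylhepta-2,6-dien-1-yl 3-(dimethylamino)propanoate | C=CCC[C@]1(CO1)[C@H](OC(=O)CCN(C)C)/C=C/[C@@H](OCc1ccc(OC)cc1)CC(C)=C | intermediate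
14 | O-(tert-butyldimethylsilyl) ketene acetal of 13 (enol ether geometry not defined) | C=CCC[C@]1(CO1)[C@H](OC(O[Si](C)(C)C(C)(C)C)=CCN(C)C)/C=C/[C@@H](OCc1ccc(OC)cc1)CC(C)=C | intermediate (not isolated)
15 | tert-butyldimethylsilyl (3R,4S)-3-{(E)-2-[(2R)-2-(but-3-en-1-yl)oxiran-2-yl]ethenyl}-2-[(dimethylamino)methyl]-4-[(4-methoxybenzyl)oxy]-6-methylhept-6-enoate (C2 epimers) | C=CCC[C@]1(CO1)/C=C/[C@H](C(CN(C)C)C(=O)O[Si](C)(C)C(C)(C)C)[C@@H](OCc1ccc(OC)cc1)CC(C)=C | intermediate (not isolated)
16 | (4R,5R)-5-[(1Z)-2-{[(tert-butyldimethylsilyl)oxy]methyl}hexa-1,5-dien-1-yl]-3-[(dimethylamino)methyl]-4-{(1S)-1-[(4-methoxybenzyl)oxy]-3-methylbut-3-en-1-yl}oxolan-2-one (C11 epimers, centre left undefined) | CN(C)CC1C(=O)O[C@H](/C=C(\CO[Si](C)(C)C(C)(C)C)CCC=C)[C@H]1[C@@H](OCc1ccc(OC)cc1)CC(C)=C | intermediate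
17 | (6R,7R,8S)-15-[(tert-butyldimethylsilyl)oxy]-13-(dimethylamino)-8-[(4-methoxybenzyl)oxy]-11,13-dihydrogermacra-1(10)Z,4Z-dien-12,6-olide (C11 epimers) | CN(C)CC1C(=O)O[C@@H]2/C=C(\CO[Si](C)(C)C(C)(C)C)CC/C=C(/C)C[C@H](OCc3ccc(OC)cc3)[C@@H]12 | intermediate
18 | N-methyl quaternary ammonium iodide of 17 | C[N+](C)(C)CC1C(=O)O[C@@H]2/C=C(\CO[Si](C)(C)C(C)(C)C)CC/C=C(/C)C[C@H](OCc3ccc(OC)cc3)[C@@H]12.[I-] | intermediate (not isolated)
19 | (6R,7R,8S)-15-[(tert-butyldimethylsilyl)oxy]-8-[(4-methoxybenzyl)oxy]germacra-1(10)Z,4Z,11(13)-trien-12,6-olide | C=C1C(=O)O[C@@H]2/C=C(\CO[Si](C)(C)C(C)(C)C)CC/C=C(/C)C[C@H](OCc3ccc(OC)cc3)[C@@H]12 | intermediate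
20 | (6R,7R,8S)-15-[(tert-butyldimethylsilyl)oxy]-8-hydroxygermacra-1(10)Z,4Z,11(13)-trien-12,6-olide | C=C1C(=O)O[C@@H]2/C=C(\CO[Si](C)(C)C(C)(C)C)CC/C=C(/C)C[C@H](O)[C@@H]12 | intermediate
21 | 1-[(tert-butyldimethylsilyl)oxy]propan-2-one | CC(=O)CO[Si](C)(C)C(C)(C)C | starting material
22 | triethyl phosphonoacetate | CCOC(=O)CP(=O)(OCC)OCC | starting material
23 | ethyl (2E)-4-[(tert-butyldimethylsilyl)oxy]-3-methylbut-2-enoate | CCOC(=O)/C=C(\C)CO[Si](C)(C)C(C)(C)C | intermediate
24 | (2E)-4-[(tert-butyldimethylsilyl)oxy]-3-methylbut-2-enoic acid | OC(=O)/C=C(\C)CO[Si](C)(C)C(C)(C)C | intermediate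
25 | (6R,7R,8S)-15-[(tert-butyldimethylsilyl)oxy]-8-{[(2E)-4-[(tert-butyldimethylsilyl)oxy]-3-methylbut-2-enoyl]oxy}germacra-1(10)Z,4Z,11(13)-trien-12,6-olide | C=C1C(=O)O[C@@H]2/C=C(\CO[Si](C)(C)C(C)(C)C)CC/C=C(/C)C[C@H](OC(=O)/C=C(\C)CO[Si](C)(C)C(C)(C)C)[C@@H]12 | intermediate
26 | (6R,7R,8S)-15-hydroxy-8-{[(2E)-4-hydroxy-3-methylbut-2-enoyl]oxy}germacra-1(10)Z,4Z,11(13)-trien-12,6-olide (CNP0233978.1) | C=C1C(=O)O[C@@H]2/C=C(\CO)CC/C=C(/C)C[C@H](OC(=O)/C=C(\C)CO)[C@@H]12 | target

## Step count and risks

Total step count: 15. Longest linear sequence: 12 steps (1, 2, 4, 5, 6, 7, 8, 9, 10, 11, 14, 15).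

Steps most likely to fail:

1. Step 8 (key step, proposed new method). Two processes may go wrong. Facial or syn/anti exchange of the π-allyl palladium species before the carboxylate closes would erode the C4=C5 geometry and the C6 configuration. An incomplete O-to-O silyl relay, or catalyst inhibition by the crude Claisen mixture, would stall the second stage. The fallback uses known chemistry and sets out from 13. The Ireland–Claisen rearrangement is run alone (LDA, TBSCl, THF/DMPU, −78 → 60 °C) and the silyl ester is hydrolysed on work-up (K2CO3, MeOH/H2O, then pH 7) to the open-chain vinyl-epoxy amino acid F1. Iodolactonisation (I2, NaHCO3, MeCN, 0 °C) closes the 12,6-lactone by anti addition across the (E)-C5=C6 bond and gives the C5-iodo epoxy lactone F2. Zinc-mediated reductive opening of the β-iodo epoxide (Zn, NH4Cl, EtOH, rt) is an anti elimination that maps the C4 and C5 configurations onto the same C4=C5 geometry and gives the C15 alcohol F3. Silylation (TBSCl, imidazole, CH2Cl2) returns to the route at 16.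

2. Step 9 (ring-closing metathesis). Intermolecular metathesis of the monosubstituted C1 vinyl group may outrun closure of a ten-membered ring that must form trans-fused to the lactone, and geometric control at the new C1=C10 bond may be lost. The fallback inverts the order of ring formation and sets out from 13 through the acid F1 of the first fallback. RCM is run on the open-chain acid as its zwitterion (Hoveyda–Grubbs II, PhMe, 1 mM, 80 °C) to give the less strained cyclodeca-1,6-diene epoxy acid F4. Pd(PPh3)4 (THF, 40 °C) then effects the same net syn-1,4 lactonisation within the ring to give the macrocyclic C15 alcohol F5. Silylation (TBSCl, imidazole) returns to the route at 17.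

3. Step 4 (catalytic asymmetric alkynylation). Enantiofacial discrimination on an α-branched acrolein may be low or of the opposite sense, and zinc acetylide formation from a non-activated alkyne may be sluggish. The fallback gives up catalyst control at C5 and sets out from 5 and 7. The lithium acetylide of 5 (n-BuLi, THF, −78 °C) adds to 7 to give the C5-epimeric propargylic alcohols F6. Red-Al reduction gives the C5-epimeric (E)-allylic alcohols F7. The Sharpless epoxidation of step 6 (D-(−)-DIPT), run as a kinetic resolution, epoxidises only the (5R)-epimer at C4=C15 and returns to the route at 10. The unreacted (5S)-epimer is separated and can be recycled by Mitsunobu inversion.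

## Further compounds

F1 | step 8 | (3R,4S)-3-{(E)-2-[(2R)-2-(but-3-en-1-yl)oxiran-2-yl]ethenyl}-2-[(dimethylamino)methyl]-4-[(4-methoxybenzyl)oxy]-6-methylhept-6-enoic acid (C2 epimers) | C=CCC[C@]1(CO1)/C=C/[C@H](C(CN(C)C)C(O)=O)[C@@H](OCc1ccc(OC)cc1)CC(C)=C
F2 | step 8 | C5-iodo epoxy lactone: 16 in which C5 carries iodine and the C4/C15 epoxide is still closed (configuration as in SMILES) | CN(C)CC1C(=O)O[C@H]([C@H](I)[C@]2(CCC=C)CO2)[C@H]1[C@@H](OCc1ccc(OC)cc1)CC(C)=C
F3 | step 8 | C15 alcohol corresponding to 16 (free CH2OH on C4) | CN(C)CC1C(=O)O[C@H](/C=C(\CO)CCC=C)[C@H]1[C@@H](OCc1ccc(OC)cc1)CC(C)=C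
F4 | step 9 | ten-membered (1(10)Z,5E)-diene epoxy amino acid: ring-closed form of F1 with the spiro C4/C15 epoxide | OC(=O)C(CN(C)C)[C@H]1/C=C/[C@@]2(CO2)CC/C=C(/C)C[C@@H]1OCc1ccc(OC)cc1
F5 | step 9 | C15 alcohol corresponding to 17 (free CH2OH on C4) | CN(C)CC1C(=O)O[C@@H]2/C=C(\CO)CC/C=C(/C)C[C@H](OCc3ccc(OC)cc3)[C@@H]12
F6 | step 4 | (9S)-9-[(4-methoxybenzyl)oxy]-11-methyl-5-methylidenedodeca-1,11-dien-7-yn-6-ol (C6 epimers) | C=CCCC(=C)C(O)C#C[C@@H](OCc1ccc(OC)cc1)CC(C)=C
F7 | step 4 | (7E,9S)-9-[(4-methoxybenzyl)oxy]-11-methyl-5-methylidenedodeca-1,7,11-trien-6-ol (C6 epimers) | C=CCCC(=C)C(O)/C=C/[C@@H](OCc1ccc(OC)cc1)CC(C)=C
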